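## Retrosynthetic overview

- Last C–C bond: pyridine C3–acyl carbon, made under blue light by nickel/photoredox/hydrogen-atom-transfer coupling of a decalin aldehyde with a 3-bromopyridine N-oxide. Fluoride then removes all silicon groups and unveils the N-hydroxypyridone.
- Pyridine C5–carbinol bond: an arylmagnesium from a 3-bromo-5-iodo-2,4-dialkoxypyridine N-oxide (made from 2-chloro-4-nitropyridine 1-oxide) adds to an epoxy ketone anti to the epoxide.
- Epoxy ketone: from D-(−)-quinic acid, whose C4 becomes the secondary carbinol. The oxirane is added by nucleophilic epoxidation anti to the silyloxy group.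
- Decalin aldehyde: from (R)-citronellal by two Wittig olefinations and an endo intramolecular Diels–Alder reaction that closes both carbocycles in one step.
- Ring order: cyclohexane (bought) → oxirane → attached to the bought pyridine; the decalin bicycle is made separately and joined last.

Assumption: the target is the drawn 1,4-dihydroxy-2-pyridone tautomer; (R)-citronellal of high ee, D-(−)-quinic acid, 2-chloro-4-nitropyridine 1-oxide and both Wittig reagents are bought.

## Route

**Step 1**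
Reactants: 1 (R)-citronellal
Product: 3 (2E,4E,7R)-7,11-dimethyldodeca-2,4,10-triene, via 4Z-triene isomer 2 (not isolated)
Conditions: (E)-crotyltriphenylphosphonium chloride, n-BuLi, THF, −78 °C → rt; then I2 (2 mol %), hexane, daylight, rt
Reagents that add atoms: (E)-but-2-en-1-yl(triphenyl)phosphonium chloride, C/C=C/C[P+](c1ccccc1)(c1ccccc1)c1ccccc1.[Cl-]
Why: Wittig olefination with the semi-stabilised allylic ylide builds the diene, and iodine-catalysed radical addition–elimination equilibrates the 4Z co-product 2 to the favoured E,E-diene, while the citronellal stereocentre (C7) is untouched.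

**Step 2**
Reactants: 3 (2E,4E,7R)-7,11-dimethyldodeca-2,4,10-triene
Product: 5 (4R,6E,8E)-4-methyldeca-6,8-dienal, via epoxide 4 (not isolated)
Conditions: mCPBA (1.0 equiv), CH2Cl2, −20 °C; then H5IO6 (1.1 equiv), THF–H2O, 0 °C
Reagents that add atoms: mCPBA, OOC(=O)c1cccc(Cl)c1
Why: Prilezhaev epoxidation is fastest at the electron-rich trisubstituted alkene (as with myrcene, the conjugated disubstituted diene reacts roughly tenfold more slowly), and periodic acid then hydrates and cleaves the epoxide (Malaprade-type glycol cleavage) to the aldehyde without touching the stereocentre.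

**Step 3**
Reactants: 5 (4R,6E,8E)-4-methyldeca-6,8-dienal
Product: 6 (2E,6R,8E,10E)-6-methyldodeca-2,8,10-trienal
Conditions: Ph3P=CHCHO (1.2 equiv), toluene, 60 °C
Reagents that add atoms: (triphenylphosphoranylidene)acetaldehyde, O=CC=P(c1ccccc1)(c1ccccc1)c1ccccc1
Why: Wittig reaction with the stabilised formylmethylene ylide gives the E-enal selectively, and the moderate temperature keeps the uncatalysed cycloaddition slow.

**Step 4**
Reactants: 6 (2E,6R,8E,10E)-6-methyldodeca-2,8,10-trienal
Product: 7 (1R,2R,4aS,6R,8aR)-2,6-dimethyl-1,2,4a,5,6,7,8,8a-octahydronaphthalene-1-carbaldehyde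
Conditions: Me2AlCl (0.25 equiv), CH2Cl2, −78 → −30 °C
Reagents that add atoms: none
Why: Lewis acid-catalysed intramolecular Diels–Alder reaction through the endo transition state with a chair tether and equatorial C6 methyl gives the trans-fused decalin, so the citronellal-derived centre sets C1, C2, C4a and C8a by substrate control.

**Step 5**
Reactants: 8 D-(−)-quinic acid
Product: 9 3,4-O-isopropylidene-D-quinic acid 1,5-lactone (lactone from the C1 carboxyl to O5, acetonide on the cis 3,4-diol, free tertiary 1-OH)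
Conditions: 2,2-dimethoxypropane, TsOH·H2O (cat.), acetone, reflux
Reagents that add atoms: 2,2-dimethoxypropane, COC(C)(C)OC
Why: Acid-catalysed transketalisation protects the cis-3,4-diol while the carboxyl lactonises onto the syn 5-OH (standard quinide formation), with all stereocentres retained.

**Step 6**
Reactants: 9 3,4-O-isopropylidene-D-quinic acid 1,5-lactone
Product: 11 (3R,4S,5R)-5-hydroxy-3,4-(isopropylidenedioxy)cyclohexan-1-one, via triol 10 (not isolated)
Conditions: NaBH4, EtOH, 0 °C → rt; then pH 6 phosphate buffer, NaIO4, H2O, 0 °C → rt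
Reagents that add atoms: none
Why: Borohydride reduction opens the lactone to the 1-hydroxymethyl triol, and Malaprade periodate cleavage of its 1,2-diol excises the former carboxyl carbon as formaldehyde, leaving the ketone with C3, C4 and C5 unchanged.

**Step 7**
Reactants: 11 (3R,4S,5R)-5-hydroxy-3,4-(isopropylidenedioxy)cyclohexan-1-one
Product: 13 (4S,5R)-4,5-(isopropylidenedioxy)cyclohex-2-en-1-one, via mesylate 12 (not isolated)
Conditions: MsCl (1.2 equiv), Et3N (3 equiv), CH2Cl2, 0 °C → rt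
Reagents that add atoms: none
Why: Mesylation of the β-hydroxyl is followed by E1cB elimination toward the ketone, giving the conjugated enone while the acetonide-bearing centres stay intact.

**Step 8**
Reactants: 13 (4S,5R)-4,5-(isopropylidenedioxy)cyclohex-2-en-1-one
Product: 14 (3R,4S)-3,4-(isopropylidenedioxy)cyclohexan-1-one
Conditions: H2 (1 atm), 10% Pd/C, EtOAc, rt
Reagents that add atoms: none
Why: Heterogeneous catalytic hydrogenation saturates the enone C=C chemoselectively, which completes removal of the former 5-oxygen and leaves the acetonide oxygen at C3 as the only β-leaving group.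

**Step 9**
Reactants: 14 (3R,4S)-3,4-(isopropylidenedioxy)cyclohexan-1-one
Product: 16 (S)-4-[(tert-butyldimethylsilyl)oxy]cyclohex-2-en-1-one, via hydroxy enone 15 (not isolated)
Conditions: TBSCl (1.5 equiv), DBU (2.5 equiv), CH2Cl2, 0 °C → rt
Reagents that add atoms: tert-butyldimethylsilyl chloride, CC(C)(C)[Si](C)(C)Cl
Why: DBU-induced E1cB β-elimination opens the acetonide at C3 with loss of acetone, and the γ-hydroxy enone 15 is silylated in situ before it can isomerise, so quinic acid C4 becomes the single S stereocentre.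

**Step 10**
Reactants: 16 (S)-4-[(tert-butyldimethylsilyl)oxy]cyclohex-2-en-1-one
Product: 17 (1R,5S,6S)-5-[(tert-butyldimethylsilyl)oxy]-7-oxabicyclo[4.1.0]heptan-2-one (epoxide trans to the silyloxy group)
Conditions: t-BuOOH (1.5 equiv), Triton B (10 mol %), THF, 0 °C
Reagents that add atoms: tert-butyl hydroperoxide, CC(C)(C)OO
Why: Weitz–Scheffer nucleophilic epoxidation occurs on the enone face anti to the bulky allylic silyloxy group, setting both epoxide centres by substrate control.

**Step 11**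
Reactants: 18 2-chloro-4-nitropyridine 1-oxide
Product: 19 2,4-bis[2-(trimethylsilyl)ethoxy]pyridine 1-oxide
Conditions: Me3SiCH2CH2OH (2.3 equiv), NaH (2.4 equiv), THF, 0 → 60 °C
Reagents that add atoms: 2-(trimethylsilyl)ethanol, C[Si](C)(C)CCO
Why: Twofold SNAr on the N-oxide-activated ring, in which the 4-nitro group is displaced first and the 2-chloride on warming.

**Step 12**
Reactants: 19 2,4-bis[2-(trimethylsilyl)ethoxy]pyridine 1-oxide
Product: 21 3-bromo-5-iodo-2,4-bis[2-(trimethylsilyl)ethoxy]pyridine 1-oxide, via 5-iodo N-oxide 20 (not isolated)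
Conditions: NIS (1.05 equiv), MeCN, 0 °C → rt; then NBS (1.1 equiv), 40 °C
Reagents that add atoms: N-iodosuccinimide, O=C1CCC(=O)N1I; N-bromosuccinimide, O=C1CCC(=O)N1Br
Why: Electrophilic aromatic halogenation goes first to C5 (para to the 2-alkoxy group and less hindered, as in 2,4-dialkoxypyridines and resorcinol diethers), and the bromonium source then fills C3, the only activated position left.

**Step 13**
Reactants: 21 3-bromo-5-iodo-2,4-bis[2-(trimethylsilyl)ethoxy]pyridine 1-oxide; 17 (1R,5S,6S)-5-[(tert-butyldimethylsilyl)oxy]-7-oxabicyclo[4.1.0]heptan-2-one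
Product: 23 (1R,2R,5S,6S)-2-{5-bromo-1-oxido-4,6-bis[2-(trimethylsilyl)ethoxy]pyridin-1-ium-3-yl}-5-[(tert-butyldimethylsilyl)oxy]-7-oxabicyclo[4.1.0]heptan-2-ol, via arylmagnesium chloride 22 (not isolated)
Conditions: i-PrMgCl·LiCl (1.05 equiv), THF, −40 °C; then 17, LaCl3·2LiCl (30 mol %), −40 → −20 °C; aq. NH4Cl
Reagents that add atoms: none
Why: Iodine–magnesium exchange (Knochel type) is much faster at C–I than at C–Br or the N-oxide C6–H, and the aryl Grignard adds 1,2 to the epoxy ketone from the face anti to the epoxide oxygen, which sets the tertiary carbinol (OH cis to the epoxide) by substrate control.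

**Step 14**
Reactants: 23 (1R,2R,5S,6S)-2-{5-bromo-1-oxido-4,6-bis[2-(trimethylsilyl)ethoxy]pyridin-1-ium-3-yl}-5-[(tert-butyldimethylsilyl)oxy]-7-oxabicyclo[4.1.0]heptan-2-ol; 7 (1R,2R,4aS,6R,8aR)-2,6-dimethyl-1,2,4a,5,6,7,8,8a-octahydronaphthalene-1-carbaldehyde
Product: 24 {5-[(1R,2R,5S,6S)-5-[(tert-butyldimethylsilyl)oxy]-2-hydroxy-7-oxabicyclo[4.1.0]heptan-2-yl]-1-oxido-2,4-bis[2-(trimethylsilyl)ethoxy]pyridin-1-ium-3-yl}[(1R,2R,4aS,6R,8aR)-2,6-dimethyl-1,2,4a,5,6,7,8,8a-octahydronaphthalen-1-yl]methanone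
Conditions: 7 (1.5 equiv), Ir[dF(CF3)ppy]2(dtbbpy)PF6 (1 mol %), NiBr2·DME (10 mol %), 4,4′-di-tert-butyl-2,2′-bipyridine (12 mol %), quinuclidine (20 mol %), K2CO3 (1.5 equiv), 1,4-dioxane, 450 nm LEDs, 25 °C
Reagents that add atoms: none
Why: Proposed new method: the triple-catalytic formyl C–H arylation (iridium photocatalyst, nickel–bipyridine, quinuclidine as hydrogen-atom-transfer catalyst) is applied for the first time to a bromopyridine N-oxide whose C–Br is flanked by two alkoxy groups and to an α-branched bicyclic aldehyde; the photo-oxidised quinuclidine radical cation abstracts the hydridic formyl hydrogen of 7 in preference to allylic or α-oxy C–H, zerovalent nickel inserts into the C3–Br bond of 23, the acyl radical is captured to give a trivalent aryl(acyl)nickel species that reductively eliminates the ketone before the secondary acyl radical can lose CO, and the reduced photocatalyst returns nickel to the zerovalent state, while the visible light is not absorbed by the N-oxide and the acyl radical leaves decalin C1 configurationally intact; the closest known reaction is the nickel/photoredox/hydrogen-atom-transfer arylation of aldehydes with simple aryl bromides.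

**Step 15**
Reactants: 24 (silyl-protected ketone N-oxide named in step 14)
Product: 25 3-[(1R,2R,4aS,6R,8aR)-2,6-dimethyl-1,2,4a,5,6,7,8,8a-octahydronaphthalene-1-carbonyl]-5-[(1R,2R,5S,6R)-2,5-dihydroxy-7-oxabicyclo[4.1.0]heptan-2-yl]-1,4-dihydroxypyridin-2(1H)-one
Conditions: TBAF (6 equiv), AcOH (6 equiv), THF, 0 °C → rt
Reagents that add atoms: none
Why: Fluoride cleaves the secondary silyl ether and triggers β-elimination of both 2-(trimethylsilyl)ethyl ethers, whose leaving groups are the stabilised N-oxide 2-olate and the vinylogous carboxylate, under buffered conditions that spare the epoxide, the tertiary alcohol and the alkene, with no stereocentre affected.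

## Compound list

1 | (R)-citronellal | C[C@H](CCC=C(C)C)CC=O | starting material
2 | (2E,4Z,7R)-7,11-dimethyldodeca-2,4,10-triene | C[C@H](CCC=C(C)C)C/C=C\C=C\C | intermediate
3 | (2E,4E,7R)-7,11-dimethyldodeca-2,4,10-triene | C[C@H](CCC=C(C)C)C/C=C/C=C/C | intermediate
4 | 2,2-dimethyl-3-[(3R,5E,7E)-3-methylnona-5,7-dien-1-yl]oxirane (both epimers at the oxirane carbon) | C[C@H](CCC1OC1(C)C)C/C=C/C=C/C | intermediate
5 | (4R,6E,8E)-4-methyldeca-6,8-dienal | C[C@H](CCC=O)C/C=C/C=C/C | intermediate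
6 | (2E,6R,8E,10E)-6-methyldodeca-2,8,10-trienal | C[C@H](CC/C=C/C=O)C/C=C/C=C/C | intermediate
7 | (1R,2R,4aS,6R,8aR)-2,6-dimethyl-1,2,4a,5,6,7,8,8a-octahydronaphthalene-1-carbaldehyde | C[C@@H]1CC[C@H]2[C@H](C=O)[C@H](C)C=C[C@@H]2C1 | intermediate
8 | D-(−)-quinic acid, (1S,3R,4S,5R)-1,3,4,5-tetrahydroxycyclohexane-1-carboxylic acid | C1[C@H]([C@H]([C@@H](C[C@@]1(C(=O)O)O)O)O)O | starting material
9 | 3,4-O-isopropylidene-D-quinic acid 1,5-lactone | O=C1O[C@@H]2C[C@@]1(O)C[C@H]3OC(C)(C)O[C@H]32 | intermediate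
10 | 1-(hydroxymethyl)-3,4-O-isopropylidenecyclohexane-1,3,4,5-tetrol (quinic acid numbering and configuration) | OC[C@]1(O)C[C@H]2OC(C)(C)O[C@H]2[C@H](O)C1 | intermediate
11 | (3R,4S,5R)-5-hydroxy-3,4-(isopropylidenedioxy)cyclohexan-1-one | O=C1C[C@H]2OC(C)(C)O[C@H]2[C@H](O)C1 | intermediate
12 | (3R,4R,5R)-3,4-(isopropylidenedioxy)-5-(methanesulfonyloxy)cyclohexan-1-one | O=C1C[C@H]2OC(C)(C)O[C@H]2[C@H](OS(C)(=O)=O)C1 | intermediate
13 | (4S,5R)-4,5-(isopropylidenedioxy)cyclohex-2-en-1-one | O=C1C[C@H]2OC(C)(C)O[C@H]2C=C1 | intermediate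
14 | (3R,4S)-3,4-(isopropylidenedioxy)cyclohexan-1-one | O=C1C[C@H]2OC(C)(C)O[C@H]2CC1 | intermediate
15 | (S)-4-hydroxycyclohex-2-en-1-one | O=C1C=C[C@@H](O)CC1 | intermediate
16 | (S)-4-[(tert-butyldimethylsilyl)oxy]cyclohex-2-en-1-one | O=C1C=C[C@@H](O[Si](C)(C)C(C)(C)C)CC1 | intermediate
17 | (1R,5S,6S)-5-[(tert-butyldimethylsilyl)oxy]-7-oxabicyclo[4.1.0]heptan-2-one | O=C1[C@@H]2O[C@@H]2[C@@H](O[Si](C)(C)C(C)(C)C)CC1 | intermediate
18 | 2-chloro-4-nitropyridine 1-oxide | [O-][n+]1ccc(cc1Cl)[N+](=O)[O-] | starting material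
19 | 2,4-bis[2-(trimethylsilyl)ethoxy]pyridine 1-oxide | [O-][n+]1ccc(OCC[Si](C)(C)C)cc1OCC[Si](C)(C)C | intermediate
20 | 5-iodo-2,4-bis[2-(trimethylsilyl)ethoxy]pyridine 1-oxide | [O-][n+]1cc(I)c(OCC[Si](C)(C)C)cc1OCC[Si](C)(C)C | intermediate
21 | 3-bromo-5-iodo-2,4-bis[2-(trimethylsilyl)ethoxy]pyridine 1-oxide | [O-][n+]1cc(I)c(OCC[Si](C)(C)C)c(Br)c1OCC[Si](C)(C)C | intermediate
22 | {5-bromo-1-oxido-4,6-bis[2-(trimethylsilyl)ethoxy]pyridin-1-ium-3-yl}magnesium chloride | [O-][n+]1cc([Mg]Cl)c(OCC[Si](C)(C)C)c(Br)c1OCC[Si](C)(C)C | intermediate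
23 | (1R,2R,5S,6S)-2-{5-bromo-1-oxido-4,6-bis[2-(trimethylsilyl)ethoxy]pyridin-1-ium-3-yl}-5-[(tert-butyldimethylsilyl)oxy]-7-oxabicyclo[4.1.0]heptan-2-ol | [O-][n+]1cc([C@]2(O)CC[C@H](O[Si](C)(C)C(C)(C)C)[C@H]3O[C@H]32)c(OCC[Si](C)(C)C)c(Br)c1OCC[Si](C)(C)C | intermediate
24 | {5-[(1R,2R,5S,6S)-5-[(tert-butyldimethylsilyl)oxy]-2-hydroxy-7-oxabicyclo[4.1.0]heptan-2-yl]-1-oxido-2,4-bis[2-(trimethylsilyl)ethoxy]pyridin-1-ium-3-yl}[(1R,2R,4aS,6R,8aR)-2,6-dimethyl-1,2,4a,5,6,7,8,8a-octahydronaphthalen-1-yl]methanone | C[C@@H]1CC[C@H]2[C@H](C(=O)c3c(OCC[Si](C)(C)C)c([C@]4(O)CC[C@H](O[Si](C)(C)C(C)(C)C)[C@H]5O[C@H]54)c[n+]([O-])c3OCC[Si](C)(C)C)[C@H](C)C=C[C@@H]2C1 | intermediate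
25 | 3-[(1R,2R,4aS,6R,8aR)-2,6-dimethyl-1,2,4a,5,6,7,8,8a-octahydronaphthalene-1-carbonyl]-5-[(1R,2R,5S,6R)-2,5-dihydroxy-7-oxabicyclo[4.1.0]heptan-2-yl]-1,4-dihydroxypyridin-2(1H)-one | C[C@@H]1CC[C@H]2[C@H](C(=O)c3c(O)c([C@]4(O)CC[C@H](O)[C@H]5O[C@H]54)cn(O)c3=O)[C@H](C)C=C[C@@H]2C1 | target

## Step count and risks

Total step count: 15.
Longest linear sequence: 9 steps (8 → 25 through steps 5–10 and 13–15).

Steps most likely to fail:

**Step 14 (the new photochemical acylation).** The C–Br bond is doubly ortho-substituted and the N-oxide and free tertiary alcohol are untested under these conditions. The fallback sets out from 23 and 7 and uses known organomagnesium chemistry. Compound 23 is treated with i-PrMgCl·LiCl (2.2 equiv, THF, −20 °C); the first equivalent deprotonates the tertiary alcohol and the second effects bromine–magnesium exchange at C3. Aldehyde 7 is added to give the secondary carbinol {5-[(1R,2R,5S,6S)-5-[(tert-butyldimethylsilyl)oxy]-2-hydroxy-7-oxabicyclo[4.1.0]heptan-2-yl]-1-oxido-2,4-bis[2-(trimethylsilyl)ethoxy]pyridin-1-ium-3-yl}[(1R,2R,4aS,6R,8aR)-2,6-dimethyl-1,2,4a,5,6,7,8,8a-octahydronaphthalen-1-yl]methanol F4 as a mixture of carbinol epimers. Oxidation with Dess–Martin periodinane (NaHCO3, CH2Cl2) brings the route back to 24.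

**Step 13 (magnesiated N-oxide plus epoxy ketone).** The Grignard reagent may add to C6 of another N-oxide molecule or deprotonate there, and the ketone may enolise. The fallback sets out from 21 and carries the plain pyridine through the organometallic step. Compound 21 is deoxygenated with bis(pinacolato)diboron (MeCN, 70 °C) to 3-bromo-5-iodo-2,4-bis[2-(trimethylsilyl)ethoxy]pyridine F2. Iodine–magnesium exchange and addition to 17 as in step 13 give (1R,2R,5S,6S)-2-{5-bromo-4,6-bis[2-(trimethylsilyl)ethoxy]pyridin-3-yl}-5-[(tert-butyldimethylsilyl)oxy]-7-oxabicyclo[4.1.0]heptan-2-ol F3. The nitrogen is then oxidised with MeReO3 (5 mol %) and 30% H2O2 in CH2Cl2, which is safe here because no alkene is present yet, and the route comes back at 23.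

**Step 12 (one-pot regioselective dihalogenation).** The C5/C3 order on the N-oxide is inferred by analogy, and ipso exchange of iodine by bromine is possible. The fallback sets out from 20, isolated after the NIS stage alone. Compound 20 is used in the step 13 protocol with 17 to give the C3–H adduct (1R,2R,5S,6S)-5-[(tert-butyldimethylsilyl)oxy]-2-{1-oxido-4,6-bis[2-(trimethylsilyl)ethoxy]pyridin-1-ium-3-yl}-7-oxabicyclo[4.1.0]heptan-2-ol F1. Its single remaining activated ring position is then brominated with NBS (MeCN, rt), and the route comes back at 23.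

## Further compounds

F1 | step 12 | (1R,2R,5S,6S)-5-[(tert-butyldimethylsilyl)oxy]-2-{1-oxido-4,6-bis[2-(trimethylsilyl)ethoxy]pyridin-1-ium-3-yl}-7-oxabicyclo[4.1.0]heptan-2-ol | [O-][n+]1cc([C@]2(O)CC[C@H](O[Si](C)(C)C(C)(C)C)[C@H]3O[C@H]32)c(OCC[Si](C)(C)C)cc1OCC[Si](C)(C)C
F2 | step 13 | 3-bromo-5-iodo-2,4-bis[2-(trimethylsilyl)ethoxy]pyridine | n1cc(I)c(OCC[Si](C)(C)C)c(Br)c1OCC[Si](C)(C)C
F3 | step 13 | (1R,2R,5S,6S)-2-{5-bromo-4,6-bis[2-(trimethylsilyl)ethoxy]pyridin-3-yl}-5-[(tert-butyldimethylsilyl)oxy]-7-oxabicyclo[4.1.0]heptan-2-ol | n1cc([C@]2(O)CC[C@H](O[Si](C)(C)C(C)(C)C)[C@H]3O[C@H]32)c(OCC[Si](C)(C)C)c(Br)c1OCC[Si](C)(C)C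
F4 | step 14 | {5-[(1R,2R,5S,6S)-5-[(tert-butyldimethylsilyl)oxy]-2-hydroxy-7-oxabicyclo[4.1.0]heptan-2-yl]-1-oxido-2,4-bis[2-(trimethylsilyl)ethoxy]pyridin-1-ium-3-yl}[(1R,2R,4aS,6R,8aR)-2,6-dimethyl-1,2,4a,5,6,7,8,8a-octahydronaphthalen-1-yl]methanol (both carbinol epimers) | C[C@@H]1CC[C@H]2[C@H](C(O)c3c(OCC[Si](C)(C)C)c([C@]4(O)CC[C@H](O[Si](C)(C)C(C)(C)C)[C@H]5O[C@H]54)c[n+]([O-])c3OCC[Si](C)(C)C)[C@H](C)C=C[C@@H]2C1
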